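## Analysis of the target

Ocophyllal B (15) is a fully aromatic benzofuran. A furan ring (O1, C2, C3, C3a, C7a) is fused through the C3a–C7a bond to a benzo ring (C3a, C4, C5, C6, C7, C7a). C2 carries a 3,4,5-trimethoxyphenyl group, C3 a methyl group, C5 a formyl group and C7 a methoxy group; C4 and C6 carry hydrogen. There is no stereocentre, so the problem is purely one of regiochemistry. The formyl and methoxy groups sit meta to each other on the benzo ring, with C7 next to the ring oxygen. The aldehyde is the most sensitive group (base, nucleophiles, air, decarbonylation on hot metal surfaces) and should appear last. The trimethoxyphenyl ring and the benzofuran are both electron-rich, so a late electrophilic formylation or halogenation of the finished skeleton would not be selective. The substituents at C5 and C7 must therefore be fixed before the benzo ring exists. The plan rests on one feature: cutting C5–C6 opens the benzo ring to the hexatriene C6=C7–C7a=C3a–C4=C5. Its central double bond is the furan C3a=C7a bond, C7 already bears the methoxy group (as an enol ether), and C5 already bears the carboxyl carbon (as an acrylate).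

## Retrosynthetic reasoning

**Aldehyde back to ester (15 ⇒ 14 ⇒ 13).** No skeletal bond is cut; the formyl carbon is taken back through benzylic alcohol 14 to methyl ester 13. The C5 carbon then passes through the hot, metal-assisted ring closure at the ester level, where it cannot decarbonylate or condense. Forward, an aryl ester must be reduced beside four aryl methyl ethers, and a benzylic alcohol oxidized without harming the electron-rich rings. Full reduction followed by a mild benzylic oxidation is more dependable than stopping a hydride reduction at the aldehyde.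

**Benzo ring (13 ⇒ 12 ⇒ 11).** The C5–C6 bond is cut and two hydrogens are returned to C5 and C6, leading through dihydro compound 12 to triene 11. C5–C6 is the only bond of the benzo ring that lies opposite the shared C3a–C7a bond. It is therefore the only cut that turns the furan double bond into the middle alkene of a hexatriene. The whole substitution pattern of the benzo ring is then written into two alkenyl arms on a furan: a 1-methoxyvinyl group at C7a and an acrylate at C3a. Forward, the step must close a six-membered ring by a six-electron electrocyclization and remove two hydrogens in the same flask, while keeping the enol ether oxygen.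

**Acrylate arm (11 ⇒ 9 + 10).** The C3a–C4 bond is cut between the furan β-carbon and the alkene, giving iodofuran 9 and methyl acrylate 10. A Heck reaction forms this sp2–sp2 bond with E geometry and needs no organometallic partner. The arm is added after the enol ether is made, because a carbonyl methylenation could not tell two esters apart.

**Enol ether (9 ⇒ 8).** The C6 methylene is removed, leading back to methyl ester 8. The ester carbonyl carbon becomes C7, the ester methoxy group becomes the C7 methoxy group, and the methylenating reagent supplies C6. No separate O-methylation is needed, and the same carboxyl group serves earlier as the handle for the iodination.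

**Iodide (8 ⇒ 7 ⇒ 5, via 6).** The C–I bond and the ester methyl are removed, giving acid 5. The iodine is placed by carboxylate-directed metalation through dianion 6. An electrophilic halogenation would have to compete with the trimethoxyphenyl ring; deprotonation beside the carboxylate avoids that.

**Carboxyl group (5 ⇒ 3, via 4).** The C7–C7a bond is cut, giving 2-aryl-3-methylfuran 3. Its only free α-position is the most acidic C–H bond of the molecule, so lithiation to 4 followed by carboxylation is unambiguous.

**Aryl–furan bond (3 ⇒ 1 + 2).** The C2–aryl bond is cut to acid 1 and aryl bromide 2. The carboxyl group of 1 sits next to the methyl group, so a decarboxylative coupling puts the aryl group exactly there. This sets the adjacent aryl/methyl pattern of C2/C3 without a regiochemical choice.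

## Alternatives that were turned down

**Alternative 1:** The furan ring is cut at C2–C3 and O1–C2. This leads to an ortho-quinone methide (the benzo ring with C3 and its methyl group) and a benzylic sulfur ylide that brings C2 with the trimethoxyphenyl group. Forward, a carbonate base would release both partners from a 2-(1-sulfonylethyl)phenol and a benzylic sulfonium salt. Conjugate addition of the ylide forms C2–C3, and displacement of the sulfide by the phenoxide forms O1–C2. The product is trans-5-bromo-7-methoxy-3-methyl-2-(3,4,5-trimethoxyphenyl)-2,3-dihydro-1-benzofuran A1 (racemic). Dehydrogenation to 5-bromo-7-methoxy-3-methyl-2-(3,4,5-trimethoxyphenyl)-1-benzofuran A2, then halogen–metal exchange and formylation, would finish the synthesis.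

- For: the benzo ring pattern is bought with a cheap phenol, the union of the halves is mild and convergent, and the step count is probably lower than that of the chosen route.
- Against: two stereocentres (C2, C3) are made only to be destroyed. The oxidation of A1 to A2 must act on a substrate with three electron-rich rings and further benzylic hydrogens. The quinone methide carries a methyl group on its exocyclic carbon and can drain away by a hydrogen shift to an ortho-vinylphenol. The aldehyde must travel as a bromide, because a free aldehyde would react with the ylide.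
- Comparison: Alternative 1 is at least as strong on step economy and on mildness. The chosen strategy never leaves the aromatic furan oxidation level, creates no stereocentre, and sets the final oxidation state of the new ring in the ring-forming flask.

**Alternative 2:** The C3–C3a bond is cut, leading to aryl vinyl ether A4, 5-(dimethoxymethyl)-1,3-dimethoxy-2-{[1-(3,4,5-trimethoxyphenyl)prop-1-en-1-yl]oxy}benzene. Its phenol part is symmetrical, with two ortho-methoxy groups and a masked para-formyl group. Irradiation near 300 nm would trigger a conrotatory six-electron closure onto a methoxy-bearing ortho carbon. The intermediate would then rearomatize by expelling that methoxy group as the alcohol. The product is 5-(dimethoxymethyl)-7-methoxy-3-methyl-2-(3,4,5-trimethoxyphenyl)-1-benzofuran A3; mild acid would free the aldehyde.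

- For: it is the shortest of the four plans, the two ortho positions are equivalent, the furan appears aromatic without any oxidant, and the whole benzo ring is purchased.
- Against: the key step runs through an excited state. E/Z isomerization, homolysis of the aryl–oxygen bond and hydrogen-shift pathways of the ring-closed ylide all compete with the eliminative route. A3 is a stronger chromophore than A4 at the same wavelength, so it screens the light and may itself be photolabile. Dilute photochemistry also scales poorly.
- Comparison: Alternative 2 is stronger on step count and on redox economy. The chosen strategy offers a ground-state thermal closure whose regiochemistry follows from connectivity alone, ordinary glassware, and a precursor built by cross-couplings of well-known scope.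

**Alternative 3:** Three bonds of the benzo ring are cut at once (C6–C7, C4–C5, C3a–C4). The pieces are the chromium carbene complex A6, (CO)5Cr=C(OMe)[4-methyl-5-(3,4,5-trimethoxyphenyl)furan-2-yl], the alkyne A7, tert-butyl(dimethyl)(prop-2-yn-1-yloxy)silane, and one carbonyl ligand. A6 would come from lithiofuran 4 of the chosen route. Heating in THF would give alkyne insertion, carbonyl insertion and ring closure of the vinylketene onto the furan β-carbon (a Dötz benzannulation). The product is 5-{[tert-butyl(dimethyl)silyl]oxymethyl}-7-methoxy-3-methyl-2-(3,4,5-trimethoxyphenyl)-1-benzofuran-4-ol A5.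

- For: three bonds form in one step from the same furan 3, the regiochemistry is predictable (the larger alkyne substituent ends up next to the new hydroxyl group), the carbene supplies the C7 methoxy group, and the temperature is mild.
- Against: A5 carries an oxygen at C4 that the target lacks. Removing it costs a sulfonylation and a reductive cleavage at a hindered position peri to the C3 methyl group, before desilylation and oxidation. Chromium is used stoichiometrically, and A5 is an air-sensitive hydroquinone monoether.
- Comparison: Alternative 3 is as strong or stronger at the ring-forming step itself (bond count, temperature). The chosen strategy delivers the benzo ring with exactly the target's substituents, uses only catalytic metal in the ring-forming step, and needs two steps after it instead of four or five.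

Key step: step 7

Remark on the chemistry: the only stereocentre that appears (C5 of 12) is formed as a racemate and is erased on aromatization, so no configuration is specified anywhere in the route.

## Route

Step 1
Reactants: 1 3-methylfuran-2-carboxylic acid; 2 5-bromo-1,2,3-trimethoxybenzene
Product: 3 3-methyl-2-(3,4,5-trimethoxyphenyl)furan
Conditions: PdCl2 (5 mol %), P(t-Bu)3·HBF4 (10 mol %), n-Bu4NCl, Cs2CO3, DMF, 170 °C (microwave)
Reagents that add atoms: none
Why: Decarboxylative cross-coupling of a heteroaromatic 2-carboxylic acid with an aryl bromide: oxidative addition of 2 to zerovalent palladium (formed from divalent PdCl2), palladation at the carboxyl-bearing carbon with loss of CO2, and reductive elimination. The 3-methyl group blocks the competing arylation at C3, and the carboxyl group fixes the aryl group next to the methyl group.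

Step 2
Reactants: 3 3-methyl-2-(3,4,5-trimethoxyphenyl)furan
Product: 5 4-methyl-5-(3,4,5-trimethoxyphenyl)furan-2-carboxylic acid, via 5-lithiofuran 4 (not isolated)
Conditions: n-BuLi, THF, −78 to 0 °C; CO2 (g), −78 °C to rt; aq. HCl
Reagents that add atoms: carbon dioxide, O=C=O
Why: α-Lithiation of a furan followed by carboxylation. The single free α-hydrogen is the most acidic C–H bond, and the aryl hydrogens next to methoxy groups are metalated much more slowly under these conditions.

Step 3
Reactants: 5 4-methyl-5-(3,4,5-trimethoxyphenyl)furan-2-carboxylic acid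
Product: 7 3-iodo-4-methyl-5-(3,4,5-trimethoxyphenyl)furan-2-carboxylic acid, via C3-lithiated lithium carboxylate 6 (not isolated)
Conditions: i-Pr2NLi (LDA, 2.2 equiv), THF, −78 °C; I2, THF, −78 °C to rt; aq. HCl
Reagents that add atoms: iodine, II
Why: Carboxylate-directed ortho-lithiation of a 2-furoic acid whose other α-position is blocked (dianion formation), then iodinolysis of the C–Li bond. The C4 methyl group is not conjugated with the carboxylate, so lateral deprotonation is not favoured, and the directed metalation avoids an electrophilic halogenation that would attack the trimethoxyphenyl ring.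

Step 4
Reactants: 7 3-iodo-4-methyl-5-(3,4,5-trimethoxyphenyl)furan-2-carboxylic acid
Product: 8 methyl 3-iodo-4-methyl-5-(3,4,5-trimethoxyphenyl)furan-2-carboxylate
Conditions: MeI, K2CO3, DMF, rt
Reagents that add atoms: iodomethane, CI
Why: SN2 O-alkylation of the carboxylate; no other nucleophilic site is present.

Step 5
Reactants: 8 methyl 3-iodo-4-methyl-5-(3,4,5-trimethoxyphenyl)furan-2-carboxylate
Product: 9 3-iodo-2-(1-methoxyethenyl)-4-methyl-5-(3,4,5-trimethoxyphenyl)furan
Conditions: Cp2TiMe2 (3 equiv), toluene–THF, 70 °C, dark; filtration through basic alumina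
Reagents that add atoms: dimethyltitanocene Cp2TiMe2, C[Ti](C)(C1C=CC=C1)C1C=CC=C1
Why: Petasis methylenation of an ester: thermolysis of Cp2TiMe2 gives Cp2Ti=CH2, which adds across the ester C=O and cycloreverts to the methyl enol ether and Cp2Ti=O. The medium is non-acidic, which the enol ether needs, and aryl iodides are inert to the titanium methylidene.

Step 6
Reactants: 9 3-iodo-2-(1-methoxyethenyl)-4-methyl-5-(3,4,5-trimethoxyphenyl)furan; 10 methyl acrylate
Product: 11 methyl (E)-3-[2-(1-methoxyethenyl)-4-methyl-5-(3,4,5-trimethoxyphenyl)furan-3-yl]prop-2-enoate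
Conditions: Pd(OAc)2 (5 mol %), n-Bu4NCl, K2CO3, DMF, 60 °C
Reagents that add atoms: none
Why: Mizoroki–Heck reaction under ligand-free phase-transfer conditions: oxidative addition at C–I, insertion of the electron-poor acrylate and syn β-hydride elimination give the E alkene. The 1,1-disubstituted, electron-rich enol ether does not compete as the alkene partner, and the basic medium and moderate temperature protect it and keep the triene from closing early.

Step 7
Reactants: 11 methyl (E)-3-[2-(1-methoxyethenyl)-4-methyl-5-(3,4,5-trimethoxyphenyl)furan-3-yl]prop-2-enoate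
Product: 13 methyl 7-methoxy-3-methyl-2-(3,4,5-trimethoxyphenyl)-1-benzofuran-5-carboxylate, via 5,6-dihydrobenzofuran 12 (not isolated)
Conditions: Pd/C (10 % Pd, 20 mol % Pd), K2CO3 (solid), o-dichlorobenzene (0.02 M, degassed), 180 °C, argon sweep
Reagents that add atoms: none
Why: Thermal six-electron electrocyclization with in situ dehydrogenation, the reaction type known for 2,3-dialkenyl furans, thiophenes and indoles. In the s-cis,s-cis conformer of 11 the triene C6=C7–C7a=C3a–C4=C5 closes suprafacially in the thermally allowed disrotatory mode, forming C5–C6 and closing the six-membered benzo ring as 5,6-dihydrobenzofuran 12, in which the furan is held as a bis(alkylidene)dihydrofuran. The aromatic stabilization of furan is small, so this dearomatizing closure should be reachable near 180 °C, and the E acrylate keeps the ester on the outside of the rotating terminus. The termini are not a matched donor–acceptor pair (C6 is the nucleophilic β-carbon of the enol ether, but C5 is the α-carbon of the acrylate), so no large polar acceleration is assumed and the closure is treated as a purely pericyclic event. On the palladium surface 12, or a tautomer formed from it by a [1,5]-hydrogen shift, loses H2 from C5 and C6; this restores the furan, creates the benzene ring and pulls the reversible closure forward. The only stereocentre formed, C5 of 12, is racemic and is erased in the same flask, so no stereocontrol is needed. The step needs chemoselectivity: dehydrogenation must be faster than aromatization by loss of methanol from a tautomer that carries hydrogen at C7, and the enol ether must neither hydrolyse nor polymerize. The first is served by having Pd/C present from the start and sweeping H2 out with argon, the second by high dilution, solid K2CO3 as acid scavenger and the fixed cis placement of the two arms on the furan, which makes ring closure faster than any bimolecular reaction.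

Step 8
Reactants: 13 methyl 7-methoxy-3-methyl-2-(3,4,5-trimethoxyphenyl)-1-benzofuran-5-carboxylate
Product: 14 [7-methoxy-3-methyl-2-(3,4,5-trimethoxyphenyl)-1-benzofuran-5-yl]methanol
Conditions: i-Bu2AlH (2.5 equiv), CH2Cl2, −78 to 0 °C; aq. potassium sodium tartrate
Reagents that add atoms: none
Why: Hydride reduction of an aryl ester to the primary alcohol with i-Bu2AlH. Full reduction is intended, so the reaction does not have to be stopped at the aldehyde, and aryl ethers and the benzofuran are inert.

Step 9
Reactants: 14 [7-methoxy-3-methyl-2-(3,4,5-trimethoxyphenyl)-1-benzofuran-5-yl]methanol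
Product: 15 7-methoxy-3-methyl-2-(3,4,5-trimethoxyphenyl)-1-benzofuran-5-carbaldehyde (ocophyllal B)
Conditions: MnO2 (activated, excess), CH2Cl2, rt
Reagents that add atoms: none
Why: MnO2 oxidation of a benzylic alcohol, which stops at the aldehyde and leaves the electron-rich rings untouched.

## Compound list

1 | 3-methylfuran-2-carboxylic acid | Cc1ccoc1C(=O)O | starting material
2 | 5-bromo-1,2,3-trimethoxybenzene | COc1cc(Br)cc(OC)c1OC | starting material
3 | 3-methyl-2-(3,4,5-trimethoxyphenyl)furan | Cc1ccoc1-c1cc(OC)c(OC)c(OC)c1 | intermediate
4 | [4-methyl-5-(3,4,5-trimethoxyphenyl)furan-2-yl]lithium | [Li]c1cc(C)c(-c2cc(OC)c(OC)c(OC)c2)o1 | intermediate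
5 | 4-methyl-5-(3,4,5-trimethoxyphenyl)furan-2-carboxylic acid | Cc1cc(C(=O)O)oc1-c1cc(OC)c(OC)c(OC)c1 | intermediate
6 | lithium 3-lithio-4-methyl-5-(3,4,5-trimethoxyphenyl)furan-2-carboxylate | Cc1c([Li])c(C(=O)O[Li])oc1-c1cc(OC)c(OC)c(OC)c1 | intermediate
7 | 3-iodo-4-methyl-5-(3,4,5-trimethoxyphenyl)furan-2-carboxylic acid | Cc1c(I)c(C(=O)O)oc1-c1cc(OC)c(OC)c(OC)c1 | intermediate
8 | methyl 3-iodo-4-methyl-5-(3,4,5-trimethoxyphenyl)furan-2-carboxylate | COC(=O)c1oc(-c2cc(OC)c(OC)c(OC)c2)c(C)c1I | intermediate
9 | 3-iodo-2-(1-methoxyethenyl)-4-methyl-5-(3,4,5-trimethoxyphenyl)furan | C=C(OC)c1oc(-c2cc(OC)c(OC)c(OC)c2)c(C)c1I | intermediate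
10 | methyl acrylate (methyl prop-2-enoate) | C=CC(=O)OC | starting material
11 | methyl (E)-3-[2-(1-methoxyethenyl)-4-methyl-5-(3,4,5-trimethoxyphenyl)furan-3-yl]prop-2-enoate | C=C(OC)c1oc(-c2cc(OC)c(OC)c(OC)c2)c(C)c1/C=C/C(=O)OC | intermediate
12 | methyl 7-methoxy-3-methyl-2-(3,4,5-trimethoxyphenyl)-5,6-dihydro-1-benzofuran-5-carboxylate (racemic at C5) | COC(=O)C1CC(OC)=C2OC(-c3cc(OC)c(OC)c(OC)c3)=C(C)C2=C1 | intermediate
13 | methyl 7-methoxy-3-methyl-2-(3,4,5-trimethoxyphenyl)-1-benzofuran-5-carboxylate | Cc1c(-c2cc(OC)c(OC)c(OC)c2)oc2c(OC)cc(C(=O)OC)cc12 | intermediate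
14 | [7-methoxy-3-methyl-2-(3,4,5-trimethoxyphenyl)-1-benzofuran-5-yl]methanol | Cc1c(-c2cc(OC)c(OC)c(OC)c2)oc2c(OC)cc(CO)cc12 | intermediate
15 | 7-methoxy-3-methyl-2-(3,4,5-trimethoxyphenyl)-1-benzofuran-5-carbaldehyde (ocophyllal B) | COc1cc(-c2oc3c(OC)cc(C=O)cc3c2C)cc(OC)c1OC | target

## Step count and least certain steps

Total: 9 steps. Longest linear sequence: 9 steps (1 to 15); 2 and 10 enter as purchased materials.

**Step 7 (key step).** The most likely failure is aromatization by the wrong exit. A hydrogen shift can place hydrogen on C7, after which loss of methanol gives an aromatic ring that has lost the C7 oxygen. Transfer of the liberated hydrogen to the acrylate double bond of unreacted triene on Pd/C, and acid-promoted hydrolysis of the enol ether at 180 °C, are the other two threats.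

Fallback: set out from iodo acid 7 and rejoin at ester 13 through a Stobbe benzannulation, which closes the same ring by an ionic acylation instead of a pericyclic step.
- Protodecarboxylation of 7 (Ag2CO3 cat., AcOH, DMSO, 120 °C) should give 4-iodo-3-methyl-2-(3,4,5-trimethoxyphenyl)furan F1.
- Iodine–magnesium exchange (i-PrMgCl·LiCl, THF, 0 °C) and quenching with DMF should give 4-methyl-5-(3,4,5-trimethoxyphenyl)furan-3-carbaldehyde F2.
- Stobbe condensation with dimethyl succinate (t-BuOK, t-BuOH) should give (E)-3-(methoxycarbonyl)-4-[4-methyl-5-(3,4,5-trimethoxyphenyl)furan-3-yl]but-3-enoic acid F3.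
- Heating F3 in Ac2O with NaOAc should acylate the free furan α-position (the future C7a) and give methyl 7-acetyloxy-3-methyl-2-(3,4,5-trimethoxyphenyl)-1-benzofuran-5-carboxylate F4.
- Methanolysis (K2CO3, MeOH) should give methyl 7-hydroxy-3-methyl-2-(3,4,5-trimethoxyphenyl)-1-benzofuran-5-carboxylate F5, and O-methylation (MeI, K2CO3, acetone) leads to 13.

**Step 5.** The ester is conjugated with the furan and flanked by iodine, so methylenation may stall. The product enol ether may also hydrolyse on contact with acidic surfaces during isolation.

Fallback: set out from acid 7 and rejoin at 9 by a ketal elimination, which makes the enol ether without a titanium alkylidene.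
- Amide coupling with N,O-dimethylhydroxylamine hydrochloride (EDC·HCl, HOBt, i-Pr2NEt, CH2Cl2) should give 3-iodo-N-methoxy-N,4-dimethyl-5-(3,4,5-trimethoxyphenyl)furan-2-carboxamide F6.
- MeMgBr (THF, −20 to 0 °C) should give 1-[3-iodo-4-methyl-5-(3,4,5-trimethoxyphenyl)furan-2-yl]ethan-1-one F7.
- CH(OMe)3, MeOH and catalytic TsOH should give 2-(1,1-dimethoxyethyl)-3-iodo-4-methyl-5-(3,4,5-trimethoxyphenyl)furan F8.
- TMSOTf with i-Pr2NEt (CH2Cl2, −20 °C) should eliminate one methoxy group and give 9.

**Step 3.** Deprotonation may occur at the wrong site (the C4 methyl group, or the aryl ring next to a methoxy group). Dianion formation may also be incomplete because the lithium carboxylate is poorly soluble at −78 °C.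

Fallback: set out from furan 3 and rejoin at triene 11 by a halogen dance, which places the halogen without a carboxylate-directed metalation.
- NBS (DMF, 0 °C) should brominate the free α-position and give 5-bromo-3-methyl-2-(3,4,5-trimethoxyphenyl)furan F9.
- i-Pr2NLi (THF, −78 °C) should remove the only ring hydrogen and trigger bromine migration to [3-bromo-4-methyl-5-(3,4,5-trimethoxyphenyl)furan-2-yl]lithium F10.
- Quenching F10 with methyl chloroformate should give methyl 3-bromo-4-methyl-5-(3,4,5-trimethoxyphenyl)furan-2-carboxylate F11.
- Methylenation with Cp2TiMe2 as in step 5 should give 3-bromo-2-(1-methoxyethenyl)-4-methyl-5-(3,4,5-trimethoxyphenyl)furan F12.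
- Heck coupling of F12 with 10 (Pd(OAc)2, P(o-tol)3, Et3N, DMF, 80 °C) leads to 11.

**Step 1.** Protodecarboxylation of 1 may outrun the coupling, with loss of the volatile furan, because oxidative addition of the electron-rich bromide 2 is slow. Homocoupling of 2 is a further drain.

Fallback: set out from bromide 2 and rejoin at 3 by a Suzuki coupling.
- Miyaura borylation (bis(pinacolato)diboron, PdCl2(dppf), KOAc, dioxane, 90 °C) should give 4,4,5,5-tetramethyl-2-(3,4,5-trimethoxyphenyl)-1,3,2-dioxaborolane F13.
- Coupling of F13 with purchased 2-bromo-3-methylfuran (Pd(PPh3)4, K2CO3, dioxane–water, 80 °C) leads to 3.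

## Further compounds

F1 | step 7 | 4-iodo-3-methyl-2-(3,4,5-trimethoxyphenyl)furan | Cc1c(I)coc1-c1cc(OC)c(OC)c(OC)c1
F2 | step 7 | 4-methyl-5-(3,4,5-trimethoxyphenyl)furan-3-carbaldehyde | Cc1c(C=O)coc1-c1cc(OC)c(OC)c(OC)c1
F3 | step 7 | (E)-3-(methoxycarbonyl)-4-[4-methyl-5-(3,4,5-trimethoxyphenyl)furan-3-yl]but-3-enoic acid | COC(=O)/C(CC(=O)O)=C/c1coc(-c2cc(OC)c(OC)c(OC)c2)c1C
F4 | step 7 | methyl 7-acetyloxy-3-methyl-2-(3,4,5-trimethoxyphenyl)-1-benzofuran-5-carboxylate | COC(=O)c1cc(OC(C)=O)c2oc(-c3cc(OC)c(OC)c(OC)c3)c(C)c2c1
F5 | step 7 | methyl 7-hydroxy-3-methyl-2-(3,4,5-trimethoxyphenyl)-1-benzofuran-5-carboxylate | COC(=O)c1cc(O)c2oc(-c3cc(OC)c(OC)c(OC)c3)c(C)c2c1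
F6 | step 5 | 3-iodo-N-methoxy-N,4-dimethyl-5-(3,4,5-trimethoxyphenyl)furan-2-carboxamide | CON(C)C(=O)c1oc(-c2cc(OC)c(OC)c(OC)c2)c(C)c1I
F7 | step 5 | 1-[3-iodo-4-methyl-5-(3,4,5-trimethoxyphenyl)furan-2-yl]ethan-1-one | CC(=O)c1oc(-c2cc(OC)c(OC)c(OC)c2)c(C)c1I
F8 | step 5 | 2-(1,1-dimethoxyethyl)-3-iodo-4-methyl-5-(3,4,5-trimethoxyphenyl)furan | COC(C)(OC)c1oc(-c2cc(OC)c(OC)c(OC)c2)c(C)c1I
F9 | step 3 | 5-bromo-3-methyl-2-(3,4,5-trimethoxyphenyl)furan | Cc1cc(Br)oc1-c1cc(OC)c(OC)c(OC)c1
F10 | step 3 | [3-bromo-4-methyl-5-(3,4,5-trimethoxyphenyl)furan-2-yl]lithium | [Li]c1oc(-c2cc(OC)c(OC)c(OC)c2)c(C)c1Br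
F11 | step 3 | methyl 3-bromo-4-methyl-5-(3,4,5-trimethoxyphenyl)furan-2-carboxylate | COC(=O)c1oc(-c2cc(OC)c(OC)c(OC)c2)c(C)c1Br
F12 | step 3 | 3-bromo-2-(1-methoxyethenyl)-4-methyl-5-(3,4,5-trimethoxyphenyl)furan | C=C(OC)c1oc(-c2cc(OC)c(OC)c(OC)c2)c(C)c1Br
F13 | step 1 | 4,4,5,5-tetramethyl-2-(3,4,5-trimethoxyphenyl)-1,3,2-dioxaborolane | COc1cc(B2OC(C)(C)C(C)(C)O2)cc(OC)c1OC
A1 | alternative 1 | trans-5-bromo-7-methoxy-3-methyl-2-(3,4,5-trimethoxyphenyl)-2,3-dihydro-1-benzofuran (racemic, one enantiomer drawn) | C[C@@H]1[C@@H](c2cc(OC)c(OC)c(OC)c2)Oc2c(OC)cc(Br)cc21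
A2 | alternative 1 | 5-bromo-7-methoxy-3-methyl-2-(3,4,5-trimethoxyphenyl)-1-benzofuran | Cc1c(-c2cc(OC)c(OC)c(OC)c2)oc2c(OC)cc(Br)cc12
A3 | alternative 2 | 5-(dimethoxymethyl)-7-methoxy-3-methyl-2-(3,4,5-trimethoxyphenyl)-1-benzofuran | Cc1c(-c2cc(OC)c(OC)c(OC)c2)oc2c(OC)cc(C(OC)OC)cc12
A4 | alternative 2 | 5-(dimethoxymethyl)-1,3-dimethoxy-2-{[1-(3,4,5-trimethoxyphenyl)prop-1-en-1-yl]oxy}benzene (alkene geometry not specified) | CC=C(Oc1c(OC)cc(C(OC)OC)cc1OC)c1cc(OC)c(OC)c(OC)c1
A5 | alternative 3 | 5-{[tert-butyl(dimethyl)silyl]oxymethyl}-7-methoxy-3-methyl-2-(3,4,5-trimethoxyphenyl)-1-benzofuran-4-ol | Cc1c(-c2cc(OC)c(OC)c(OC)c2)oc2c(OC)cc(CO[Si](C)(C)C(C)(C)C)c(O)c12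
A6 | alternative 3 | pentacarbonyl{methoxy[4-methyl-5-(3,4,5-trimethoxyphenyl)furan-2-yl]methylidene}chromium, (CO)5Cr=C(OMe)(furyl) | COC(c1cc(C)c(-c2cc(OC)c(OC)c(OC)c2)o1)=[Cr](=C=O)(=C=O)(=C=O)(=C=O)=C=O
A7 | alternative 3 | tert-butyl(dimethyl)(prop-2-yn-1-yloxy)silane | C#CCO[Si](C)(C)C(C)(C)C
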